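**Plan**
- The retrosynthesis first removes four O-benzyl groups, then cuts the depside at the aryl C–O bond between ring A C4 and the ester oxygen, not at the acyl C–O bond.
- This leaves a ring B carboxylate as the nucleophile and a ring A aryl(2,4,6-trimethoxyphenyl)iodonium salt as the aryl donor. The C4–I bond goes back through a boronate and a 4-triflate to the 4-OH of atraric acid. The ring B carboxyl goes back to a formyl group on 3,4,5-tris(benzyloxy)toluene, whose methyl group is the reduced ester carbon of methyl 3,4,5-tris(benzyloxy)benzoate.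
- Enabling feature: ring A C4 is para to the CO2Me on C1 and next to the C3 methyl, so this aryl leaves trivalent iodine readily. The ring B C1 carbonyl lies between O2 and the C6 methyl, so it is a poor acyl electrophile but a normal carboxylate nucleophile.
- Forward: both benzene rings are bought intact and no ring is formed. Ring A is elaborated in steps 1–5 and ring B in steps 6–10; the two are joined in step 11 and unmasked in step 12.
- The target has no stereocentre, so no stereochemistry has to be set.

Key step: step 11

Assumption: ring A is numbered from the carbon bearing CO2Me and ring B from the carbon bearing the depside carbonyl; methyl 3,4,5-tris(benzyloxy)benzoate is taken to be a catalogue gallate derivative, so ring B enters with its three benzyl ethers in place and no free pyrogallol has to be handled.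

**Route**

Step 1
Reactants: 1 atraric acid (methyl 2,4-dihydroxy-3,6-dimethylbenzoate)
Product: 2 methyl 2-hydroxy-3,6-dimethyl-4-[(trifluoromethanesulfonyl)oxy]benzoate
Conditions: Tf2O (1.05 equiv), pyridine, CH2Cl2, −20 to 0 °C
Reagents that add atoms: trifluoromethanesulfonic anhydride, O=S(=O)(OS(=O)(=O)C(F)(F)F)C(F)(F)F
Why: Selective O-triflation (sulfonylation of a phenol) should take place at the free 4-OH, because the 2-OH is held in a hydrogen bond to the ester carbonyl and is flanked by the ester and the C3 methyl.

Step 2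
Reactants: 2 methyl 2-hydroxy-3,6-dimethyl-4-[(trifluoromethanesulfonyl)oxy]benzoate; 3 benzyl bromide
Product: 4 methyl 2-(benzyloxy)-3,6-dimethyl-4-[(trifluoromethanesulfonyl)oxy]benzoate
Conditions: K2CO3, Bu4NI (cat.), DMF, 50 °C
Reagents that add atoms: none
Why: Williamson etherification of the remaining chelated phenol should proceed under carbonate in DMF at moderate temperature, conditions that an aryl triflate normally tolerates.

Step 3
Reactants: 4 methyl 2-(benzyloxy)-3,6-dimethyl-4-[(trifluoromethanesulfonyl)oxy]benzoate
Product: 5 methyl 2-(benzyloxy)-3,6-dimethyl-4-(4,4,5,5-tetramethyl-1,3,2-dioxaborolan-2-yl)benzoate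
Conditions: B2pin2, PdCl2(dppf) (3 mol%), KOAc, 1,4-dioxane, 90 °C
Reagents that add atoms: bis(pinacolato)diboron, CC1(C)OB(OC1(C)C)B1OC(C)(C)C(C)(C)O1
Why: In this Miyaura borylation, zerovalent palladium should insert readily into the C–OTf bond para to the ester, and the weak base KOAc spares the methyl ester and the benzyl ether.

Step 4
Reactants: 5 methyl 2-(benzyloxy)-3,6-dimethyl-4-(4,4,5,5-tetramethyl-1,3,2-dioxaborolan-2-yl)benzoate
Product: 6 methyl 2-(benzyloxy)-4-iodo-3,6-dimethylbenzoate
Conditions: CuI (10 mol%), 1,10-phenanthroline (20 mol%), KI, MeOH/H2O 4:1, air, 80 °C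
Reagents that add atoms: potassium iodide, [K+].[I-]
Why: Copper-catalysed aerobic iododeboronation (a halodeboronation akin to Chan–Lam coupling) should replace boron by iodine only at the ipso carbon, and it avoids electrophilic iodine that could attack the free C5–H para to the benzyloxy group.

Step 5
Reactants: 6 methyl 2-(benzyloxy)-4-iodo-3,6-dimethylbenzoate; 7 1,3,5-trimethoxybenzene
Product: 9 [3-(benzyloxy)-4-(methoxycarbonyl)-2,5-dimethylphenyl](2,4,6-trimethoxyphenyl)iodonium tosylate, via hydroxy(tosyloxy)iodoarene 8 (not isolated)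
Conditions: mCPBA, TsOH·H2O, MeCN, 50 °C; then 1,3,5-trimethoxybenzene, rt; precipitation with Et2O
Reagents that add atoms: p-toluenesulfonic acid (used as monohydrate), Cc1ccc(S(=O)(=O)O)cc1
Why: One-pot peracid oxidation of the aryl iodide to a hydroxy(tosyloxy)-λ3-iodane followed by electrophilic aromatic substitution on 1,3,5-trimethoxybenzene is the standard synthesis of aryl(trimethoxyphenyl)iodonium tosylates and should give the salt, the arene being added only after the oxidation so that it is not itself oxidised.

Step 6
Reactants: 10 methyl 3,4,5-tris(benzyloxy)benzoate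
Product: 11 [3,4,5-tris(benzyloxy)phenyl]methanol
Conditions: LiAlH4, THF, 0 °C to rt; then H2O, aq NaOH
Reagents that add atoms: none
Why: Hydride reduction of the ester with LiAlH4 should give the primary benzylic alcohol, while the aryl benzyl ethers are inert to hydride.

Step 7
Reactants: 11 [3,4,5-tris(benzyloxy)phenyl]methanol
Product: 12 1,2,3-tris(benzyloxy)-5-(chloromethyl)benzene
Conditions: SOCl2 (1.2 equiv), DMF (cat.), CH2Cl2, 0 °C to rt
Reagents that add atoms: thionyl chloride, O=S(Cl)Cl
Why: Deoxychlorination of the benzylic alcohol through its chlorosulfite should be fast for this electron-rich benzyl system, and brief contact with HCl in CH2Cl2 at or below rt is not expected to cleave aryl benzyl ethers.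

Step 8
Reactants: 12 1,2,3-tris(benzyloxy)-5-(chloromethyl)benzene
Product: 13 1,2,3-tris(benzyloxy)-5-methylbenzene (3,4,5-tris(benzyloxy)toluene)
Conditions: LiBHEt3 (1.2 equiv), THF, 0 °C to rt
Reagents that add atoms: none
Why: SN2 displacement of the primary benzylic chloride by the hydride of lithium triethylborohydride (reductive dehalogenation) should give the ring methyl group without touching the O-benzyl groups, which a hydrogenolytic deoxygenation would not spare.

Step 9
Reactants: 13 1,2,3-tris(benzyloxy)-5-methylbenzene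
Product: 15 2,3,4-tris(benzyloxy)-6-methylbenzaldehyde, via aryl iminium chloride 14 (not isolated)
Conditions: POCl3, DMF, 0 °C then 75 °C; then aq NaOAc, rt
Reagents that add atoms: N,N-dimethylformamide, CN(C)C=O; water, O
Why: In this Vilsmeier–Haack formylation the chloroiminium electrophile should attack the electron-rich ring at the only kind of free position (C2 and C6 are equivalent by symmetry, each ortho to the methyl and para to a benzyloxy group), and aqueous acetate hydrolyses the iminium salt to the aldehyde.

Step 10
Reactants: 15 2,3,4-tris(benzyloxy)-6-methylbenzaldehyde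
Product: 16 2,3,4-tris(benzyloxy)-6-methylbenzoic acid
Conditions: NaClO2, NaH2PO4, 2-methyl-2-butene, t-BuOH/THF/H2O, rt
Reagents that add atoms: sodium chlorite, [Na+].[O-]Cl=O
Why: Pinnick oxidation should convert the hindered aryl aldehyde into the acid under buffered conditions, the alkene scavenging hypochlorous acid so that the electron-rich ring is not chlorinated and the benzyl ethers stay intact.

Step 11
Reactants: 16 2,3,4-tris(benzyloxy)-6-methylbenzoic acid; 9 [3-(benzyloxy)-4-(methoxycarbonyl)-2,5-dimethylphenyl](2,4,6-trimethoxyphenyl)iodonium tosylate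
Product: 19 methyl 2-(benzyloxy)-3,6-dimethyl-4-{[2,3,4-tris(benzyloxy)-6-methylbenzoyl]oxy}benzoate, via caesium carboxylate 17 (not isolated), via iodonium carboxylate 18 (not isolated)
Conditions: 16, Cs2CO3 (1.0 equiv), toluene, rt; then 9 (1.1 equiv), 100 °C
Reagents that add atoms: none
Why: The caesium carboxylate 17 should exchange with tosylate to give the T-shaped aryl(trimethoxyphenyl)-λ3-iodane carboxylate 18, and ligand coupling at trivalent iodine through a three-centre transition state then joins the carboxylate oxygen to the ipso carbon (ring A C4) while 2-iodo-1,3,5-trimethoxybenzene departs. The closest known reaction type is the metal-free O-arylation of carboxylic acids by diaryliodonium salts, which is established for 2,6-disubstituted benzoates and for aryl(2,4,6-trimethoxyphenyl) salts. No ring is closed and no stereocentre is formed; the only new bond is ring A C4–O. The step needs transfer of the ring A aryl and not of the trimethoxyphenyl group, which is secured because three methoxy donors make the latter the poorest aryl to accept a nucleophile, while ring A C4 is para to CO2Me and ortho to the C3 methyl. The carbonyl carbon of ring B, shielded by O2 and the C6 methyl, is never attacked, so the hindrance that slows acylation plays no part. Benzylation of ring A O2 removes the only phenoxide that could compete as a nucleophile.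

Step 12
Reactants: 19 methyl 2-(benzyloxy)-3,6-dimethyl-4-{[2,3,4-tris(benzyloxy)-6-methylbenzoyl]oxy}benzoate
Product: 20 methyl 2-hydroxy-3,6-dimethyl-4-[(2,3,4-trihydroxy-6-methylbenzoyl)oxy]benzoate (CNP0249278.0)
Conditions: H2 (1 atm), 10% Pd/C, EtOAc, rt; filtration under argon
Reagents that add atoms: none
Why: Heterogeneous catalytic hydrogenolysis should cleave all four benzylic C–O bonds under neutral conditions in a non-nucleophilic solvent, which leaves the aryl ester, the methyl ester and the ring methyls untouched.

**Compound list**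
1 | atraric acid (methyl 2,4-dihydroxy-3,6-dimethylbenzoate) | COC(=O)c1c(C)cc(O)c(C)c1O | starting material
2 | methyl 2-hydroxy-3,6-dimethyl-4-[(trifluoromethanesulfonyl)oxy]benzoate | COC(=O)c1c(C)cc(OS(=O)(=O)C(F)(F)F)c(C)c1O | intermediate
3 | benzyl bromide | BrCc1ccccc1 | starting material
4 | methyl 2-(benzyloxy)-3,6-dimethyl-4-[(trifluoromethanesulfonyl)oxy]benzoate | COC(=O)c1c(C)cc(OS(=O)(=O)C(F)(F)F)c(C)c1OCc1ccccc1 | intermediate
5 | methyl 2-(benzyloxy)-3,6-dimethyl-4-(4,4,5,5-tetramethyl-1,3,2-dioxaborolan-2-yl)benzoate | COC(=O)c1c(C)cc(B2OC(C)(C)C(C)(C)O2)c(C)c1OCc1ccccc1 | intermediate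
6 | methyl 2-(benzyloxy)-4-iodo-3,6-dimethylbenzoate | COC(=O)c1c(C)cc(I)c(C)c1OCc1ccccc1 | intermediate
7 | 1,3,5-trimethoxybenzene | COc1cc(OC)cc(OC)c1 | starting material
8 | methyl 2-(benzyloxy)-4-[hydroxy(tosyloxy)-λ3-iodanyl]-3,6-dimethylbenzoate | COC(=O)c1c(C)cc(I(O)OS(=O)(=O)c2ccc(C)cc2)c(C)c1OCc1ccccc1 | intermediate (not isolated)
9 | [3-(benzyloxy)-4-(methoxycarbonyl)-2,5-dimethylphenyl](2,4,6-trimethoxyphenyl)iodonium tosylate | COC(=O)c1c(C)cc([I+]c2c(OC)cc(OC)cc2OC)c(C)c1OCc1ccccc1.Cc1ccc(S(=O)(=O)[O-])cc1 | intermediate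
10 | methyl 3,4,5-tris(benzyloxy)benzoate | COC(=O)c1cc(OCc2ccccc2)c(OCc2ccccc2)c(OCc2ccccc2)c1 | starting material
11 | [3,4,5-tris(benzyloxy)phenyl]methanol | OCc1cc(OCc2ccccc2)c(OCc2ccccc2)c(OCc2ccccc2)c1 | intermediate
12 | 1,2,3-tris(benzyloxy)-5-(chloromethyl)benzene | ClCc1cc(OCc2ccccc2)c(OCc2ccccc2)c(OCc2ccccc2)c1 | intermediate
13 | 1,2,3-tris(benzyloxy)-5-methylbenzene | Cc1cc(OCc2ccccc2)c(OCc2ccccc2)c(OCc2ccccc2)c1 | intermediate
14 | N-[2,3,4-tris(benzyloxy)-6-methylbenzylidene]-N-methylmethanaminium chloride | Cc1cc(OCc2ccccc2)c(OCc2ccccc2)c(OCc2ccccc2)c1C=[N+](C)C.[Cl-] | intermediate (not isolated)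
15 | 2,3,4-tris(benzyloxy)-6-methylbenzaldehyde | Cc1cc(OCc2ccccc2)c(OCc2ccccc2)c(OCc2ccccc2)c1C=O | intermediate
16 | 2,3,4-tris(benzyloxy)-6-methylbenzoic acid | Cc1cc(OCc2ccccc2)c(OCc2ccccc2)c(OCc2ccccc2)c1C(=O)O | intermediate
17 | caesium 2,3,4-tris(benzyloxy)-6-methylbenzoate | Cc1cc(OCc2ccccc2)c(OCc2ccccc2)c(OCc2ccccc2)c1C(=O)[O-].[Cs+] | intermediate (not isolated)
18 | [3-(benzyloxy)-4-(methoxycarbonyl)-2,5-dimethylphenyl](2,4,6-trimethoxyphenyl)iodonium 2,3,4-tris(benzyloxy)-6-methylbenzoate | COC(=O)c1c(C)cc([I+]c2c(OC)cc(OC)cc2OC)c(C)c1OCc1ccccc1.Cc1cc(OCc2ccccc2)c(OCc2ccccc2)c(OCc2ccccc2)c1C(=O)[O-] | intermediate (not isolated)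
19 | methyl 2-(benzyloxy)-3,6-dimethyl-4-{[2,3,4-tris(benzyloxy)-6-methylbenzoyl]oxy}benzoate | COC(=O)c1c(C)cc(OC(=O)c2c(C)cc(OCc3ccccc3)c(OCc3ccccc3)c2OCc2ccccc2)c(C)c1OCc1ccccc1 | intermediate
20 | methyl 2-hydroxy-3,6-dimethyl-4-[(2,3,4-trihydroxy-6-methylbenzoyl)oxy]benzoate | COC(=O)c1c(C)cc(OC(=O)c2c(C)cc(O)c(O)c2O)c(C)c1O | target

**Step count**
Total: 12 steps. Longest linear sequence: 7 steps (steps 1–5, 11 and 12 from atraric acid; the ring B branch, steps 6–10 followed by 11 and 12, is of the same length).

**Steps most likely to fail**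

Step 11. Ligand coupling at iodine may be slower than hydrolysis or thermal breakdown of the salt, or part of the trimethoxyphenyl group may be transferred in place of ring A. The fallback forms the same ester by acyl transfer; it sets out from boronate 5 and acid 16 and returns at 19. Oxidation of 5 with NaBO3·4H2O in THF/H2O at rt should give the phenol methyl 2-(benzyloxy)-4-hydroxy-3,6-dimethylbenzoate F1. Treatment of 16 with trifluoroacetic anhydride in toluene at rt should form in the flask the mixed anhydride 2,3,4-tris(benzyloxy)-6-methylbenzoic trifluoroacetic anhydride F2. This acylium-like species is the classical answer to the hindered carbonyl of depside acids and should acylate F1 to give 19.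

Step 5. The hindered, electron-poor iodide may be oxidised incompletely, or the warm sulfonic acid and peracid may cleave the benzyl ether. The fallback separates oxidation from arylation and avoids strong acid; it sets out from iodide 6 and returns at 9. Oxidation of 6 with NaBO3·4H2O in acetic acid at 45 °C should give the isolable diacetate methyl 2-(benzyloxy)-4-(diacetoxy-λ3-iodanyl)-3,6-dimethylbenzoate F3. Condensation of F3 with 7 in 2,2,2-trifluoroethanol at rt should give [3-(benzyloxy)-4-(methoxycarbonyl)-2,5-dimethylphenyl](2,4,6-trimethoxyphenyl)iodonium acetate F4. Anion exchange with TsOH·H2O in MeCN and precipitation with Et2O then gives 9.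

Step 9. Substitution at the crowded position between the methyl and a benzyloxy group may be slow, and the hot acidic chlorophosphate medium may cleave the neighbouring benzyl ether. The fallback installs the carboxyl carbon through an aryl anion; it sets out from 13 and returns at 16, so that aldehyde 15 and step 10 are bypassed. Bromination of 13 with N-bromosuccinimide in MeCN at 0 °C should give 1,2,3-tris(benzyloxy)-4-bromo-5-methylbenzene F5. Bromine–lithium exchange with n-BuLi in THF at −78 °C gives [2,3,4-tris(benzyloxy)-6-methylphenyl]lithium F6, which is trapped at once with CO2 and gives 16 after acidification with aq HCl.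

**Further compounds**
F1 | step 11 | methyl 2-(benzyloxy)-4-hydroxy-3,6-dimethylbenzoate | COC(=O)c1c(C)cc(O)c(C)c1OCc1ccccc1
F2 | step 11 | 2,3,4-tris(benzyloxy)-6-methylbenzoic trifluoroacetic anhydride | Cc1cc(OCc2ccccc2)c(OCc2ccccc2)c(OCc2ccccc2)c1C(=O)OC(=O)C(F)(F)F
F3 | step 5 | methyl 2-(benzyloxy)-4-(diacetoxy-λ3-iodanyl)-3,6-dimethylbenzoate | COC(=O)c1c(C)cc(I(OC(C)=O)OC(C)=O)c(C)c1OCc1ccccc1
F4 | step 5 | [3-(benzyloxy)-4-(methoxycarbonyl)-2,5-dimethylphenyl](2,4,6-trimethoxyphenyl)iodonium acetate | COC(=O)c1c(C)cc([I+]c2c(OC)cc(OC)cc2OC)c(C)c1OCc1ccccc1.CC(=O)[O-]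
F5 | step 9 | 1,2,3-tris(benzyloxy)-4-bromo-5-methylbenzene | Cc1cc(OCc2ccccc2)c(OCc2ccccc2)c(OCc2ccccc2)c1Br
F6 | step 9 | [2,3,4-tris(benzyloxy)-6-methylphenyl]lithium | [Li]c1c(C)cc(OCc2ccccc2)c(OCc2ccccc2)c1OCc1ccccc1
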